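I decided to reckon one number for these flasks: how much free nucleophile the electrophile meets during the run.

| setting | east | west | north-west |
|---|---|---|---|
| electrophile | 0.30 M | 0.30 M | 0.30 M |
| nucleophile | 0.600 M | 0.900 M | 1.30 M |
| solid base | 0.0900 M | 0.0900 M | 0.0900 M |
| time | 6.0 h | 6.0 h | 6.0 h |

    electrophile + nucleophile → acid set free + target (k1 = 3.1 × 10⁻⁵ M⁻¹ s⁻¹)
    nucleophile + acid set free ⇌ protonated nucleophile, settled at all times (K2 = 46 M⁻¹)
    acid set free + free base ⇌ salt of the base, settled at all times (K3 = 3800 M⁻¹)
    solid base ⇌ free base, rate k4*(cs4 - [free base]) while solid is left; crystals form when [free base] > cs4 (cs4 = 0.11 M, k4 = 2.7 × 10⁻⁵ s⁻¹)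
    free base → decomposition product (k5 = 1.5 × 10⁻⁸ s⁻¹)
    nucleophile + acid set free ⇌ idle adduct, settled at all times (K6 = 0.80 M⁻¹)

- for acid set free the idle adduct is counted in
- as a solid, counted per litre of solution: solid base
- at the start none of the solid base is in solution
- run time (east): 6.0 h

* part of the electrophile that has reacted at the end, east
* part of the electrophile that has reacted at the end, west
* part of the electrophile that has reacted at the end, north-west
* what raising the concentration of nucleophile from its lowest to its highest value here does to the part of the electrophile that has reacted (changes below 5 percentage points count as none) (it falls / no change / it rises)

**What matters.** Call that number the exposure E: the rate constant of the main step times time times free nucleophile. The electrophile left is then about exp(−E) of its charge, a pseudo-first-order view. With nucleophile as charged, E for east came to 0.402. A rate constant high by half shifted my figure for east by 12 percentage points, so it had to be good. Through the base it brings into solution, a dissolution coefficient or solubility off by half shifted my figure for east by 0.72 points. The equilibrium constants I weighed by size. At the start in east, nucleophile held acid bound against free at 28 to one. The idle adduct took 1.74% of what protonated nucleophile took. Decomposition over the run came to 0.0324% of any free base standing.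

**The number.** East first made acid at 0.0201 M h⁻¹, faster than base arrived, at 0.0107 M h⁻¹, so I let the surplus acid take nucleophile. Base binds acid more strongly than nucleophile does, so I counted all dissolved base, D = 0.0642 M, as salt. That is less than the 0.0900 M charged. A first pass on charged nucleophile gave 0.0993 M reacted in east. Each target costs one nucleophile, and its acid, unless base meets it, costs another, so I put the loss by the end at 0.134 M. Taking half of that, I put the average free nucleophile in east at 0.533 M, and the exposure E, rate constant times time times average free nucleophile, came to 0.357. For east that gave me 30.0%. The same steps gave west 41.3%. For north-west, E = 0.775 gave 53.9%. My verdict on the trend: it rises.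

**The forecast.** It gave 30% for east, 42% for west and 54% for north-west, and said it rises, holding that “more nucleophile gives clearly more conversion”.

**The result.** The simulation gave 29.8% for east, 41.0% for west and 53.4% for north-west; for the part reacted, from lowest to highest nucleophile, it rises, by 24 points. The forecast is right, and the north-west figure moved 5 points with nucleophile at 1.13 M or 1.49 M, or with time at 5.13 h or 6.99 h. Read back from east's result, the exposure was 0.354, against my 0.357. For the west flask read at 1.5 h, the same steps gave E = 0.145, hence 13.5%, and that flask stood at 13.5%.

The constants are invented; the flask was simulated.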